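**Strategy.** Ring B, the benzene ring shared by the dioxepinone and the hydroxyphthalide, is hexasubstituted; its carbons are called b1 (ether O), b2 (ester O), b3 (CH2OH), b4 (OH), b5 (lactone C=O) and b6 (lactol CH). The para oxygens on b1 and b4 flanking b6 and b5 are the imprint of a 2-silyloxyfuran–alkyne cycloaddition, so everything rests on cutting b4–b5 and b6–b1. In one operation furan 18, a 2-triisopropylsilyloxyfuran with a MOM-protected hydroxymethyl group at C4 and the ring A 2-bromobenzoyl group already on its 3-oxygen, adds to ynal 20 and the oxygen bridge opens, giving ring B with phenol, ester, aldehyde and silyl ether differentiated.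

Key step: step 12

Assumption: the lactol carbon epimerises by ring–chain tautomerism in acid or base, so it is fixed only in steps 16–17 and 29 must be isolated cold from neutral aprotic solution; 11–14, 21 and 25–27 are racemic, and 1 and 7 are taken as catalogue compounds.

**Ring A acid**

Step 1
Reactants: 1 4-methoxy-2,5-dimethylbenzoic acid
Product: 2 4-methoxy-2,5-dimethyl-3-nitrobenzoic acid
Conditions: fuming HNO3 (1.1 equiv), Ac2O, AcOH, 0 °C
Reagents that add atoms: nitric acid, O[N+](=O)[O-]
Why: Electrophilic aromatic nitration by acetyl nitrate; C3 is ortho to the methoxy group, ortho to a methyl group and meta to the carboxyl group, so all directors agree, and the only other free position (C6) has no oxygen activation.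

Step 2
Reactants: 2 4-methoxy-2,5-dimethyl-3-nitrobenzoic acid
Product: 3 3-amino-4-methoxy-2,5-dimethylbenzoic acid
Conditions: H2 (1 atm), Pd/C (10 wt%), MeOH, 23 °C
Reagents that add atoms: none
Why: Catalytic hydrogenation of a nitroarene to the aniline; no halogen or other reducible group is present yet.

Step 3
Reactants: 3 3-amino-4-methoxy-2,5-dimethylbenzoic acid
Product: 4 3-amino-6-bromo-4-methoxy-2,5-dimethylbenzoic acid
Conditions: NBS (1.0 equiv), DMF, 0 °C
Reagents that add atoms: N-bromosuccinimide, O=C1CCC(=O)N1Br
Why: Electrophilic aromatic bromination para to the amino group, which is the only unsubstituted ring position, so the bromine lands next to the carboxyl group without a regiochemical alternative.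

Step 4
Reactants: 4 3-amino-6-bromo-4-methoxy-2,5-dimethylbenzoic acid
Product: 6 2-bromo-4-methoxy-3,6-dimethylbenzoic acid, via arenediazonium hydrogen sulfate 5 (not isolated)
Conditions: NaNO2, 20% aq H2SO4, 0 °C; then 50% aq H3PO2, 0 → 23 °C
Reagents that add atoms: none
Why: Diazotisation followed by hydrodediazoniation with hypophosphorous acid (reductive deamination) removes the auxiliary amino group and leaves the bromide and the acid untouched.

**Furan and ynal**

Step 5
Reactants: 7 benzyl 3-hydroxypropanoate
Product: 8 benzyl 3-(methoxymethoxy)propanoate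
Conditions: MOMCl (1.5 equiv), iPr2NEt (2 equiv), CH2Cl2, 0 → 23 °C
Reagents that add atoms: chloromethyl methyl ether, COCCl
Why: O-Alkylation of the primary alcohol by the oxocarbenium ion from MOMCl gives the MOM acetal under conditions too mild for beta-elimination.

Step 6
Reactants: 8 benzyl 3-(methoxymethoxy)propanoate; 9 diethyl oxalate
Product: 11 1-benzyl 4-ethyl 2-[(methoxymethoxy)methyl]-3-oxobutanedioate, via lithium enolate 10 (not isolated)
Conditions: LDA (1.1 equiv), THF, −78 °C; cannulate into 9 (1.5 equiv), −78 °C; 1 M HCl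
Reagents that add atoms: none
Why: Crossed Claisen condensation of an ester enolate with non-enolisable diethyl oxalate; at −78 °C the beta-alkoxy enolate does not eliminate and liberated ethoxide does not exchange the benzyl ester.

Step 7
Reactants: 11 1-benzyl 4-ethyl 2-[(methoxymethoxy)methyl]-3-oxobutanedioate
Product: 13 benzyl 3-[(methoxymethoxy)methyl]-4,5-dioxooxolane-3-carboxylate, via hydroxymethyl adduct 12 (not isolated)
Conditions: 37% aq HCHO (1.2 equiv), K2CO3 (0.3 equiv), THF–H2O, 0 → 23 °C
Reagents that add atoms: formaldehyde, C=O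
Why: Aldol hydroxymethylation at the doubly activated carbon, then 5-exo-trig lactonisation of the new primary alcohol onto the oxalyl ethyl ester (the classical oxalyl ester–formaldehyde route to alpha-keto-gamma-lactones); the racemic quaternary centre is destroyed in step 8.

Step 8
Reactants: 13 benzyl 3-[(methoxymethoxy)methyl]-4,5-dioxooxolane-3-carboxylate
Product: 15 3-hydroxy-4-[(methoxymethoxy)methyl]furan-2(5H)-one, via beta-keto acid 14 (not isolated)
Conditions: H2 (1 atm), Pd/C (10 wt%), EtOAc, 23 °C; then 45 °C
Reagents that add atoms: none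
Why: Hydrogenolysis of the benzyl ester gives a beta-keto acid that decarboxylates under neutral conditions to the enol (isotetronic acid) form, so the extra carboxyl carbon leaves without the hot acid that would cleave the MOM ether.

Step 9
Reactants: 6 2-bromo-4-methoxy-3,6-dimethylbenzoic acid; 15 3-hydroxy-4-[(methoxymethoxy)methyl]furan-2(5H)-one
Product: 17 4-[(methoxymethoxy)methyl]-2-oxo-2,5-dihydrofuran-3-yl 2-bromo-4-methoxy-3,6-dimethylbenzoate, via acid chloride 16 (not isolated)
Conditions: 6, (COCl)2, DMF (cat.), CH2Cl2, 23 °C, evaporate; then 15, Et3N, DMAP (0.1 equiv), CH2Cl2, 0 → 23 °C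
Reagents that add atoms: none
Why: O-Acylation of the acidic enol by the acid chloride (nucleophilic catalysis by DMAP) installs ring A as a doubly ortho-substituted, migration-resistant enol ester that is only a weak donor on the future diene.

Step 10
Reactants: 17 4-[(methoxymethoxy)methyl]-2-oxo-2,5-dihydrofuran-3-yl 2-bromo-4-methoxy-3,6-dimethylbenzoate
Product: 18 4-[(methoxymethoxy)methyl]-2-[(triisopropylsilyl)oxy]furan-3-yl 2-bromo-4-methoxy-3,6-dimethylbenzoate
Conditions: TIPSOTf (1.2 equiv), Et3N (1.5 equiv), CH2Cl2, 0 °C; pentane, filter, used crude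
Reagents that add atoms: triisopropylsilyl triflate, CC(C)[Si](OS(=O)(=O)C(F)(F)F)(C(C)C)C(C)C
Why: Soft enolisation of the butenolide at C5 and O-silylation gives the aromatic 2-silyloxyfuran, the standard preparation of such dienes; excess amine keeps the silyl triflate from attacking the MOM ether.

Step 11
Reactants: 19 methyl 4-hydroxybut-2-ynoate
Product: 20 methyl 4-oxobut-2-ynoate
Conditions: activated MnO2 (10 equiv), CH2Cl2, 23 °C; Celite filtration, solution used at once
Reagents that add atoms: none
Why: Heterogeneous oxidation of a propargylic alcohol to the ynal gives a neutral, acid-free solution of the labile dienophile.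

**Key step and endgame**

Step 12
Reactants: 18 4-[(methoxymethoxy)methyl]-2-[(triisopropylsilyl)oxy]furan-3-yl 2-bromo-4-methoxy-3,6-dimethylbenzoate; 20 methyl 4-oxobut-2-ynoate
Product: 22 methyl 4-[(2-bromo-4-methoxy-3,6-dimethylbenzoyl)oxy]-2-formyl-6-hydroxy-5-[(methoxymethoxy)methyl]-3-[(triisopropylsilyl)oxy]benzoate, via oxanorbornadiene 21 (not isolated)
Conditions: 20 (1.5 equiv), toluene, 0 → 40 °C; then PPTS (5 mol%), 23 °C
Reagents that add atoms: none
Why: Normal-demand Diels–Alder reaction: the electron-rich silyloxyfuran 18 (largest HOMO coefficient at C5, the vinylogous terminus of the silyl ketene acetal) adds across the doubly activated alkyne of 20 to give oxanorbornadiene 21, which ionises at the silyloxy-bearing bridgehead (oxocarbenium stabilised by O–Si) and loses the proton of the other bridgehead, so the former furan oxygen becomes the b4 phenol. This is the known benzannulation of 2-silyloxyfurans with acetylenic dienophiles to para-silyloxyphenols. Ring B is closed by an intermolecular (4+2) cycloaddition that forms b4–b5 and b6–b1 together, followed by C–O heterolysis of the bridge and aromatisation. No stereocentre remains in 22; the two bridgehead centres of racemic 21 vanish on opening. The step needs regioselectivity: the formyl group is the stronger acceptor, so the alkyne carbon beta to it (the ester-bearing one) is the electrophilic terminus and pairs with furan C5, while the 3-aroyloxy group is too weak a donor to move the largest coefficient to C2. Chemoselectivity for cycloaddition over vinylogous aldol addition to the aldehyde follows from the absence of a Lewis acid.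

Step 13
Reactants: 22 methyl 4-[(2-bromo-4-methoxy-3,6-dimethylbenzoyl)oxy]-2-formyl-6-hydroxy-5-[(methoxymethoxy)methyl]-3-[(triisopropylsilyl)oxy]benzoate
Product: 23 methyl 4-[(2-bromo-4-methoxy-3,6-dimethylbenzoyl)oxy]-2-formyl-3,6-dihydroxy-5-[(methoxymethoxy)methyl]benzoate
Conditions: TBAF (1.1 equiv), AcOH (1.5 equiv), THF, 0 °C
Reagents that add atoms: none
Why: Fluoride-induced cleavage of the aryl silyl ether; the acetic acid buffer protonates the b1 phenoxide at once so the neighbouring aroyl ester does not migrate, and ester, aldehyde and MOM ether are untouched.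

Step 14
Reactants: 23 methyl 4-[(2-bromo-4-methoxy-3,6-dimethylbenzoyl)oxy]-2-formyl-3,6-dihydroxy-5-[(methoxymethoxy)methyl]benzoate
Product: 24 methyl 6-formyl-8-hydroxy-3-methoxy-9-[(methoxymethoxy)methyl]-1,4-dimethyl-11-oxo-11H-dibenzo[b,e][1,4]dioxepine-7-carboxylate
Conditions: CuI (0.2 equiv), N,N-dimethylglycine (0.4 equiv), Cs2CO3 (2.5 equiv), 1,4-dioxane, 90 °C
Reagents that add atoms: none
Why: Intramolecular Ullmann-type O-arylation: the b1 phenoxide, the more stable (ortho-formyl-conjugated) of the two possible catechol phenoxides so that the hindered aroyl ester stays on b2, displaces the bromide activated by its ortho ester and closes the seven-membered dioxepinone ring.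

Step 15
Reactants: 24 methyl 6-formyl-8-hydroxy-3-methoxy-9-[(methoxymethoxy)methyl]-1,4-dimethyl-11-oxo-11H-dibenzo[b,e][1,4]dioxepine-7-carboxylate
Product: 26 racemic lactol triol (target constitution with unassigned lactol carbon), via MOM-protected lactol 25 (not isolated)
Conditions: 3 M aq HCl, THF, 45 °C
Reagents that add atoms: water, O
Why: Acid-catalysed acetal hydrolysis removes the MOM ether, and the methyl ester is cleaved with anchimeric assistance by the hydrate of the neighbouring formyl group (pseudo-ester pathway of 2-formylbenzoates), closing the hydroxyphthalide as the racemate; the hindered depsidone ester and the aryl methyl ether are stable to aqueous acid.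

Step 16
Reactants: 26 racemic lactol triol
Product: 28 (R)-configured tripropionate (propionyl on the lactol oxygen and on the CH2O and phenol oxygens), via racemic bis-propionate 27 (not isolated)
Conditions: (EtCO)2O (4 equiv), benzotetramisole (0.1 equiv, enantiomer that delivers (R)-28), iPr2NEt (4 equiv), CHCl3, 0 °C
Reagents that add atoms: propionic anhydride, CCC(=O)OC(=O)CC
Why: Acylative dynamic kinetic resolution by chiral isothiourea acyl transfer: the primary alcohol and phenol are acylated without stereochemical consequence, the lactol epimerises through base-mediated ring opening faster than it is acylated, and the acyl isothiouronium ion from the chosen catalyst enantiomer should select the R lactol by the aryl recognition known for benzylic alcohols (a pilot run checks the sense).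

Step 17
Reactants: 28 (R)-configured tripropionate
Product: 29 CNP0321962.1, the (R)-lactol target
Conditions: immobilised Candida antarctica lipase B, n-BuOH (10 equiv), MTBE, 25 °C; filter, concentrate cold
Reagents that add atoms: none
Why: Lipase-catalysed alcoholysis in an aprotic medium removes the primary, aryl and acylal propionates through the neutral acyl-enzyme, so the lactol oxygen is released protonated and the R centre set in step 16 is not opened to the achiral formyl carboxylate.

**Compound list**

1 | 4-methoxy-2,5-dimethylbenzoic acid | COc1cc(C)c(C(=O)O)cc1C | starting material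
2 | 4-methoxy-2,5-dimethyl-3-nitrobenzoic acid | COc1c([N+](=O)[O-])c(C)c(C(=O)O)cc1C | intermediate
3 | 3-amino-4-methoxy-2,5-dimethylbenzoic acid | COc1c(N)c(C)c(C(=O)O)cc1C | intermediate
4 | 3-amino-6-bromo-4-methoxy-2,5-dimethylbenzoic acid | COc1c(N)c(C)c(C(=O)O)c(Br)c1C | intermediate
5 | 4-bromo-3-carboxy-6-methoxy-2,5-dimethylbenzenediazonium hydrogen sulfate | COc1c([N+]#N)c(C)c(C(=O)O)c(Br)c1C.OS(=O)(=O)[O-] | intermediate (not isolated)
6 | 2-bromo-4-methoxy-3,6-dimethylbenzoic acid | COc1cc(C)c(C(=O)O)c(Br)c1C | intermediate
7 | benzyl 3-hydroxypropanoate | OCCC(=O)OCc1ccccc1 | starting material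
8 | benzyl 3-(methoxymethoxy)propanoate | COCOCCC(=O)OCc1ccccc1 | intermediate
9 | diethyl oxalate | CCOC(=O)C(=O)OCC | starting material
10 | lithium 1-(benzyloxy)-3-(methoxymethoxy)prop-1-en-1-olate | [Li+].COCOCC=C([O-])OCc1ccccc1 | intermediate (not isolated)
11 | 1-benzyl 4-ethyl 2-[(methoxymethoxy)methyl]-3-oxobutanedioate (racemic) | CCOC(=O)C(=O)C(COCOC)C(=O)OCc1ccccc1 | intermediate
12 | 1-benzyl 4-ethyl 2-(hydroxymethyl)-2-[(methoxymethoxy)methyl]-3-oxobutanedioate (racemic) | CCOC(=O)C(=O)C(CO)(COCOC)C(=O)OCc1ccccc1 | intermediate (not isolated)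
13 | benzyl 3-[(methoxymethoxy)methyl]-4,5-dioxooxolane-3-carboxylate (racemic) | O=C1OCC(COCOC)(C(=O)OCc2ccccc2)C1=O | intermediate
14 | 3-[(methoxymethoxy)methyl]-4,5-dioxooxolane-3-carboxylic acid (racemic) | O=C1OCC(COCOC)(C(=O)O)C1=O | intermediate (not isolated)
15 | 3-hydroxy-4-[(methoxymethoxy)methyl]furan-2(5H)-one | COCOCC1=C(O)C(=O)OC1 | intermediate
16 | 2-bromo-4-methoxy-3,6-dimethylbenzoyl chloride | COc1cc(C)c(C(=O)Cl)c(Br)c1C | intermediate (not isolated)
17 | 4-[(methoxymethoxy)methyl]-2-oxo-2,5-dihydrofuran-3-yl 2-bromo-4-methoxy-3,6-dimethylbenzoate | COCOCC1=C(OC(=O)c2c(C)cc(OC)c(C)c2Br)C(=O)OC1 | intermediate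
18 | 4-[(methoxymethoxy)methyl]-2-[(triisopropylsilyl)oxy]furan-3-yl 2-bromo-4-methoxy-3,6-dimethylbenzoate | COCOCc1coc(O[Si](C(C)C)(C(C)C)C(C)C)c1OC(=O)c1c(C)cc(OC)c(C)c1Br | intermediate (key-step precursor)
19 | methyl 4-hydroxybut-2-ynoate | COC(=O)C#CCO | starting material
20 | methyl 4-oxobut-2-ynoate | COC(=O)C#CC=O | intermediate (key-step precursor)
21 | methyl 5-[(2-bromo-4-methoxy-3,6-dimethylbenzoyl)oxy]-3-formyl-6-[(methoxymethoxy)methyl]-4-[(triisopropylsilyl)oxy]-7-oxabicyclo[2.2.1]hepta-2,5-diene-2-carboxylate (racemic) | COC(=O)C1=C(C=O)C2(O[Si](C(C)C)(C(C)C)C(C)C)OC1C(COCOC)=C2OC(=O)c1c(C)cc(OC)c(C)c1Br | intermediate (not isolated)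
22 | methyl 4-[(2-bromo-4-methoxy-3,6-dimethylbenzoyl)oxy]-2-formyl-6-hydroxy-5-[(methoxymethoxy)methyl]-3-[(triisopropylsilyl)oxy]benzoate | COC(=O)c1c(O)c(COCOC)c(OC(=O)c2c(C)cc(OC)c(C)c2Br)c(O[Si](C(C)C)(C(C)C)C(C)C)c1C=O | intermediate (key-step product)
23 | methyl 4-[(2-bromo-4-methoxy-3,6-dimethylbenzoyl)oxy]-2-formyl-3,6-dihydroxy-5-[(methoxymethoxy)methyl]benzoate | COC(=O)c1c(O)c(COCOC)c(OC(=O)c2c(C)cc(OC)c(C)c2Br)c(O)c1C=O | intermediate
24 | methyl 6-formyl-8-hydroxy-3-methoxy-9-[(methoxymethoxy)methyl]-1,4-dimethyl-11-oxo-11H-dibenzo[b,e][1,4]dioxepine-7-carboxylate | COc1cc(C)c2c(c1C)Oc1c(C=O)c(C(=O)OC)c(O)c(COCOC)c1OC2=O | intermediate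
25 | racemic depsidone hydroxyphthalide with the CH2O group still MOM-protected | COc1cc(C)c2c(c1C)Oc1c(c(COCOC)c(O)c3c1C(O)OC3=O)OC2=O | intermediate (not isolated)
26 | racemic lactol triol (target constitution) | COc1cc(C)c2c(c1C)Oc1c(c(CO)c(O)c3c1C(O)OC3=O)OC2=O | intermediate
27 | racemic lactol with propionyl on the CH2O and phenol oxygens | COc1cc(C)c2c(c1C)Oc1c(c(COC(=O)CC)c(OC(=O)CC)c3c1C(O)OC3=O)OC2=O | intermediate (not isolated)
28 | (R)-tripropionate (R at the acyloxyphthalide carbon) | COc1cc(C)c2c(c1C)Oc1c(c(COC(=O)CC)c(OC(=O)CC)c3c1[C@H](OC(=O)CC)OC3=O)OC2=O | intermediate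
29 | CNP0321962.1 (R at the lactol carbon) | COc1cc(C)c2c(c1C)Oc1c(c(CO)c(O)c3c1[C@H](O)OC3=O)OC2=O | target

**Totals.** 17 steps in all; longest linear sequence 12 steps (steps 1–4 or 5–8, then 9, 10, 12–17).

**Steps most likely to fail**

Step 12. Regiocontrol may erode because the ester acceptor competes with the formyl group, or the doubly activated ynal may oligomerise before it is trapped. Fallback, setting out from 18: cycloaddition with prop-2-ynal (toluene, 60 °C), whose single acceptor leaves no ambiguity, and the same bridge opening should give the ester-free formyl phenol F1 (b5 bears hydrogen). The only unsubstituted ring B position, ortho to the new phenol, is then iodinated (NIS, MeCN, 0 °C) to the aryl iodide F2. Methoxycarbonylation (Pd(OAc)2, Xantphos, CO 1 atm, MeOH, Et3N, 60 °C), selective for the iodide over the doubly ortho-substituted bromide, rejoins the route at 22.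

Step 14. Oxidative addition at the doubly ortho-substituted bromide may be slow while the b1 phenoxide is held in a chelate with the neighbouring formyl group, leaving time for aroyl migration or base-induced loss of the aldehyde. Fallback, setting out from 23: acid-catalysed isomerisation of the formyl ester to its cyclic pseudo-ester (CSA 5 mol%, MeOH, 23 °C) gives the 3-methoxyphthalide phenol F3, in which the aldehyde is masked and the phenoxide is free. The ring is then closed by a C–O coupling on zerovalent palladium through oxidative addition and reductive elimination (Pd(OAc)2, tBuXPhos, K3PO4, toluene, 80 °C) to the methoxyphthalide depsidone F4. The aqueous acid of step 15 opens the pseudo-ester and the MOM ether together and returns to the route at 26.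

Step 17 (with the polyacylation of step 16). The hindered aryl propionate may be cleaved slowly by the enzyme, and the free lactol may lose configurational purity by ring–chain tautomerism while the remaining esters are still being removed. Fallback, setting out from 26: the phenol and CH2OH oxygens are tied as a cyclic silylene (tBu2Si(OTf)2, 2,6-lutidine, CH2Cl2, 0 °C) to give the silylene-protected lactol F5, so that the resolution of step 16 (1.5 equiv anhydride) acylates only the lactol and gives the silylene (R)-propionate F6. HF·pyridine (THF, 0 °C), to which the acylal is stable, gives the (R)-monopropionate diol F7, and a short lipase alcoholysis of this single acylal ester under the conditions of step 17 arrives at 29.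

**Further compounds**

F1 | step 12 | 3-formyl-5-hydroxy-6-[(methoxymethoxy)methyl]-2-[(triisopropylsilyl)oxy]phenyl 2-bromo-4-methoxy-3,6-dimethylbenzoate | O=Cc1cc(O)c(COCOC)c(OC(=O)c2c(C)cc(OC)c(C)c2Br)c1O[Si](C(C)C)(C(C)C)C(C)C
F2 | step 12 | 3-formyl-5-hydroxy-4-iodo-6-[(methoxymethoxy)methyl]-2-[(triisopropylsilyl)oxy]phenyl 2-bromo-4-methoxy-3,6-dimethylbenzoate | O=Cc1c(I)c(O)c(COCOC)c(OC(=O)c2c(C)cc(OC)c(C)c2Br)c1O[Si](C(C)C)(C(C)C)C(C)C
F3 | step 14 | 4,7-dihydroxy-3-methoxy-6-[(methoxymethoxy)methyl]-1-oxo-1,3-dihydro-2-benzofuran-5-yl 2-bromo-4-methoxy-3,6-dimethylbenzoate (racemic) | COCOCc1c(OC(=O)c2c(C)cc(OC)c(C)c2Br)c(O)c2C(OC)OC(=O)c2c1O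
F4 | step 14 | racemic depsidone 3-methoxyphthalide with MOM-protected CH2O group | COc1cc(C)c2c(c1C)Oc1c(c(COCOC)c(O)c3c1C(OC)OC3=O)OC2=O
F5 | step 17 | racemic lactol with a di-tert-butylsilylene bridge between the phenol and CH2O oxygens | COc1cc(C)c2c(c1C)Oc1c(c3CO[Si](C(C)(C)C)(C(C)(C)C)Oc3c3c1C(O)OC3=O)OC2=O
F6 | step 17 | (R)-lactol propionate with the di-tert-butylsilylene bridge | COc1cc(C)c2c(c1C)Oc1c(c3CO[Si](C(C)(C)C)(C(C)(C)C)Oc3c3c1[C@H](OC(=O)CC)OC3=O)OC2=O
F7 | step 17 | (R)-lactol propionate with free CH2OH and phenol | COc1cc(C)c2c(c1C)Oc1c(c(CO)c(O)c3c1[C@H](OC(=O)CC)OC3=O)OC2=O
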